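If each catalyst has to turn over 21.7 times to carry the whole maple charge, that number, substrate charged over free catalyst charged, is the turnover load, and you want to know whether the catalyst can pay it.

| flask | substrate | free catalyst | time |
|---|---|---|---|
| ash | 0.400 M | 0.00200 M |  |
| birch | 0.200 M | 0.00200 M |  |
| maple | 0.130 M | 0.00600 M | 98 h |

- ash run (time / h: [target] / M): 5.6: 0.0629; 17: 0.1423; 32: 0.1994; 51: 0.2348; 73: 0.2593; 98: 0.2739
- birch run (time / h: [target] / M): 5.6: 0.0367; 17: 0.0855; 32: 0.1200; 51: 0.1482; 73: 0.1581; 98: 0.1665

(scatter of a reading: 0.001 M)

- apparent order in [substrate] of the starting rate, round the charge of the ash run (the rate where two percent of its substrate have turned into target) (one fixed amount of target, the same in the runs compared)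
- target in the maple run at 98 h, as a share of the substrate charged

- Overall: substrate -> target, with free catalyst as catalyst.
- Constant volume, constant temperature.
- What is held in complexes is read along with the free species.
- An order is taken over about fifteen percent of the charge, up and down.

By 98 h the readings show 137 turns per catalyst charged in the ash run and 83.2 in the birch run, both more than the maple load. So, if turns per catalyst carry over from those charges to the maple run, catalyst life need not stop it, and the question becomes one of time.

Here is my own ladder of clocks, each being substrate not yet target over its rate, and supposing that rate follows the catalyst, which no run tests. Birch's opening clock, scaled to maple's catalyst, is 10.2 h. Birch's last interval, scaled the same way, gives 37.4 h. Both are shorter than the 98 h asked. The slower clock, held throughout, leaves 7.28% of the maple charge, so my own estimate, which is no bound, is 92.7%. The first readings of ash and birch give a mean order of 0.777 between the two charges.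

The forecast says 0.7 (0.5 to 0.88) for the local order at the ash charge, a little below its own mean order near 0.75, and 96% (88% to 99.5%) for the maple run, higher than my estimate, judging that “the catalyst is probably dying”.

The flask gives an order of 0.80 round the ash charge and 96.9% in the maple run at 98 h.

    free catalyst + substrate ⇌ catalyst-substrate complex, settled at all times (0.7050 L mol⁻¹)
    catalyst-substrate complex → target + free catalyst (31.00 h⁻¹)
    catalyst-substrate complex → spent catalyst + substrate (0.1145 h⁻¹)
    2 substrate → homo dimer (0.03042 L mol⁻¹ h⁻¹)

The path from catalyst-substrate complex to spent catalyst and substrate makes no difference to that maple target. The maple target comes to 21.0 turns per catalyst charged, just under its load of 21.7. The birch run made a quarter of its charge, 25.0 turns per catalyst, by 8.12 h.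

(The runs are simulated for an exercise; noise was put on by code.)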